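**Assumption:** labdane atom numbering (C1–C20) is used for all compounds; "axial/equatorial" refer to the chair of ring A.

## Retrosynthetic overview

1. Rings A and B, with C4, C5, C9, C10 and both ring-A oxygens, are taken intact from andrographolide (1); no ring is built.
2. Last disconnections: C13–H (carboxylate-directed asymmetric hydrogenation) and C12=C13 (Wittig with a four-carbon carboxy-ylide), back to a C12 aldehyde carried as its dimethyl acetal.
3. Key C–O step: the axial C3 acetate comes from the C3 ketone by a formaldehyde-driven Tishchenko ester formation at O19 that hands hydride to C3 from the C19 face, then O3-acetylation and loss of the formate.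
4. Earlier: C3 ketone by secondary-selective oxidation; the 7-ene from the 8(17)-ene by hydrogen-atom-transfer isomerisation; the C12 aldehyde by epoxidation/periodate excision of the lactone of 1.

## Route

Step 1
Reactants: 1 andrographolide
Product: 2 12,13-epoxy-12,13-dihydroandrographolide (both oxirane diastereomers)
Conditions: t-BuOOH (decane), DBU, THF, 0 → 23 °C
Reagents that add atoms: tert-butyl hydroperoxide CC(C)(C)OO
Why: Weitz–Scheffer nucleophilic epoxidation: the peroxide anion adds only to the electron-poor C12=C13 bond (the site where soft nucleophiles attack 1) and closes the oxirane, the electron-rich C8(17) alkene is untouched, and the two new oxirane centres are destroyed in step 2 so their configuration does not matter.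

Step 2
Reactants: 2 12,13-epoxy-12,13-dihydroandrographolide
Product: 4 (3R)-12,12-dimethoxy-13,14,15,16-tetranor-ent-labd-8(17)-ene-3,19-diol, via aldehyde 3 (not isolated)
Conditions: H5IO6 (1.1 equiv), THF–H2O, 0 → 23 °C; then HC(OMe)3, PPTS, MeOH, 23 °C
Reagents that add atoms: trimethyl orthoformate COC(OC)OC
Why: Periodic acid opens the oxirane to the 12,13-glycol and cleaves it (Malaprade glycol cleavage), excising the lactone as a keto-lactone, and acid-catalysed acetalisation in methanol masks the C12 aldehyde for steps 3–5; no stereocentre is touched.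

Step 3
Reactants: 4 (3R)-12,12-dimethoxy-13,14,15,16-tetranor-ent-labd-8(17)-ene-3,19-diol
Product: 5 (3R)-12,12-dimethoxy-13,14,15,16-tetranor-ent-labd-7-ene-3,19-diol
Conditions: (salen)CoCl [salen = N,N′-bis(3,5-di-tert-butylsalicylidene)ethane-1,2-diaminate] (3 mol%), PhSiH3 (6 mol%), benzene, 23 °C
Reagents that add atoms: none
Why: Hydrogen-atom-transfer alkene isomerisation: a cobalt hydride adds H reversibly to the 1,1-disubstituted alkene to give the tertiary C8 radical, and back-abstraction from the unhindered C7 methylene (not from the shielded tertiary C9–H) gives the trisubstituted 7-ene, so C9 keeps its configuration.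

Step 4
Reactants: 5 (3R)-12,12-dimethoxy-13,14,15,16-tetranor-ent-labd-7-ene-3,19-diol
Product: 6 19-hydroxy-12,12-dimethoxy-13,14,15,16-tetranor-ent-labd-7-en-3-one
Conditions: (NH4)6Mo7O24·4H2O (10 mol%), 30% H2O2, K2CO3, Bu4NCl, THF, 23 °C
Reagents that add atoms: none
Why: Molybdate/hydrogen peroxide alcohol oxidation under carbonate buffering oxidises secondary hydroxyls in preference to primary ones and does not epoxidise alkenes, so only the wrongly configured C3 carbinol becomes a ketone while the C19 hydroxyl, the 7-ene and the acetal survive.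

Step 5
Reactants: 6 19-hydroxy-12,12-dimethoxy-13,14,15,16-tetranor-ent-labd-7-en-3-one
Product: 9 (3S)-3-acetoxy-12,12-dimethoxy-13,14,15,16-tetranor-ent-labd-7-en-19-ol, via 19-O-formyl axial 3-alcohol 7 (not isolated), via 3-acetate 19-formate 8 (not isolated)
Conditions: SmI2 (30 mol%), CH2O (freshly cracked, THF solution, 6 equiv), THF, −10 °C; evaporate; then Ac2O, DMAP, Et3N, CH2Cl2, 23 °C; then KHCO3, MeOH, 0 °C
Reagents that add atoms: acetic anhydride CC(=O)OC(C)=O
Why: Proposed new method: the C19 hydroxyl adds to formaldehyde on a trivalent samarium alkoxide to form a hemiformal (new C–O bond), whose hydride is passed through a six-membered transition state to the C3 carbonyl from the face carrying the axial C19, i.e. along the equatorial direction, so the C3–O bond becomes axial and trans to C19 (3S) while O19 is left as a formate; the free axial 3-hydroxyl is then acetylated and the formate, far more labile than the hindered acetate, is removed by bicarbonate/methanol to give the 3-acetate/19-alcohol with no protecting-group steps; the closest known reaction is the samarium-catalysed Evans–Tishchenko reduction of β-hydroxy ketones with higher aldehydes to anti-1,3-diol monoesters, and what is new is formaldehyde as the hydride donor (a traceless formate relay), the ring-locked α-quaternary substrate and the one-flask differentiation of the two oxygens.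

Step 6
Reactants: 10 (E)-crotonic acid; 11 triphenylphosphine hydrobromide
Product: 12 (1-carboxypropan-2-yl)triphenylphosphonium bromide (racemic)
Conditions: MeCN, 80 °C
Reagents that add atoms: none
Why: Phospha-Michael (conjugate) addition of triphenylphosphine to the protonated enoic acid gives the β-phosphonio acid, and its racemic stereocentre is lost on ylide formation.

Step 7
Reactants: 9 (3S)-3-acetoxy-12,12-dimethoxy-13,14,15,16-tetranor-ent-labd-7-en-19-ol; 12 (1-carboxypropan-2-yl)triphenylphosphonium bromide
Product: 15 (3S)-3-acetoxy-19-hydroxy-ent-labda-7,12-dien-15-oic acid (12E/12Z mixture), via ylide 13 (not isolated), via aldehyde 14 (not isolated)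
Conditions: 9: PPTS, acetone–H2O, 50 °C; 12: NaN(SiMe3)2 (2 equiv per 12), THF, 0 °C; then combine (3 equiv ylide), THF, −78 → 0 °C; 1 M HCl work-up
Reagents that add atoms: none
Why: Mild acetal hydrolysis followed by Wittig olefination with the carboxylate-bearing non-stabilised ylide (which cannot eliminate phosphine because the carboxylate is already anionic) forms C12=C13 and brings in C13–C16 as the free acid at −78 to 0 °C, where the hindered axial acetate is not attacked; the E/Z ratio is unimportant because C13 is set in step 8.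

Step 8
Reactants: 15 (3S)-3-acetoxy-19-hydroxy-ent-labda-7,12-dien-15-oic acid (12E/12Z mixture)
Product: 16 (3S,4R,5S,9R,10S,13R)-3-acetoxy-19-hydroxy-ent-labd-7-en-15-oic acid (CNP0138726.1)
Conditions: Ru(OAc)2[(S)-BINAP] (2 mol%), H2 (100 atm), MeOH, 30 °C
Reagents that add atoms: none
Why: Noyori-type carboxylate-directed asymmetric hydrogenation: the acid binds ruthenium through its carboxylate so only the 12-ene is reduced (the unfunctionalised 7-ene is inert), and because the chelating CH2CO2 arm sits on C13 itself the ligand selects the face of C13 that receives hydrogen, so both alkene isomers should converge on 13R.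

## Compound list

1 | andrographolide (3R, 3-OH equatorial; 14S; 12E) | O[C@@H]1CC[C@]2(C)[C@H](CCC(=C)[C@H]2C/C=C3/C(=O)OC[C@H]3O)[C@]1(C)CO | starting material
2 | 12,13-epoxy-12,13-dihydroandrographolide (oxirane epimers at C12/C13) | O[C@@H]1CC[C@]2(C)[C@H](CCC(=C)[C@H]2CC3OC34C(=O)OC[C@H]4O)[C@]1(C)CO | intermediate
3 | (3R)-3,19-dihydroxy-13,14,15,16-tetranor-ent-labd-8(17)-en-12-al (not isolated) | O[C@@H]1CC[C@]2(C)[C@H](CCC(=C)[C@H]2CC=O)[C@]1(C)CO | intermediate
4 | (3R)-12,12-dimethoxy-13,14,15,16-tetranor-ent-labd-8(17)-ene-3,19-diol | O[C@@H]1CC[C@]2(C)[C@H](CCC(=C)[C@H]2CC(OC)OC)[C@]1(C)CO | intermediate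
5 | (3R)-12,12-dimethoxy-13,14,15,16-tetranor-ent-labd-7-ene-3,19-diol | O[C@@H]1CC[C@]2(C)[C@H](CC=C(C)[C@H]2CC(OC)OC)[C@]1(C)CO | intermediate
6 | 19-hydroxy-12,12-dimethoxy-13,14,15,16-tetranor-ent-labd-7-en-3-one | O=C1CC[C@]2(C)[C@H](CC=C(C)[C@H]2CC(OC)OC)[C@]1(C)CO | intermediate
7 | (3S)-3-hydroxy (axial)-12,12-dimethoxy-13,14,15,16-tetranor-ent-labd-7-en-19-yl formate (not isolated) | O[C@H]1CC[C@]2(C)[C@H](CC=C(C)[C@H]2CC(OC)OC)[C@]1(C)COC=O | intermediate
8 | (3S)-3-acetoxy (axial)-12,12-dimethoxy-13,14,15,16-tetranor-ent-labd-7-en-19-yl formate (not isolated) | CC(=O)O[C@H]1CC[C@]2(C)[C@H](CC=C(C)[C@H]2CC(OC)OC)[C@]1(C)COC=O | intermediate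
9 | (3S)-3-acetoxy (axial)-12,12-dimethoxy-13,14,15,16-tetranor-ent-labd-7-en-19-ol | CC(=O)O[C@H]1CC[C@]2(C)[C@H](CC=C(C)[C@H]2CC(OC)OC)[C@]1(C)CO | intermediate
10 | (E)-crotonic acid | C/C=C/C(=O)O | starting material
11 | triphenylphosphine hydrobromide (triphenylphosphonium bromide) | [Br-].[PH+](c1ccccc1)(c1ccccc1)c1ccccc1 | starting material
12 | (1-carboxypropan-2-yl)triphenylphosphonium bromide (racemic) | CC(CC(=O)O)[P+](c1ccccc1)(c1ccccc1)c1ccccc1.[Br-] | intermediate
13 | sodium 3-(triphenylphosphoranylidene)butanoate (ylide, not isolated) | CC(CC(=O)[O-])=P(c1ccccc1)(c1ccccc1)c1ccccc1.[Na+] | intermediate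
14 | (3S)-3-acetoxy-19-hydroxy-13,14,15,16-tetranor-ent-labd-7-en-12-al (not isolated) | CC(=O)O[C@H]1CC[C@]2(C)[C@H](CC=C(C)[C@H]2CC=O)[C@]1(C)CO | intermediate
15 | (3S)-3-acetoxy-19-hydroxy-ent-labda-7,12-dien-15-oic acid (12E/12Z mixture) | CC(=O)O[C@H]1CC[C@]2(C)[C@H](CC=C(C)[C@H]2CC=C(C)CC(=O)O)[C@]1(C)CO | intermediate
16 | (3S,4R,5S,9R,10S,13R)-3-acetoxy-19-hydroxy-ent-labd-7-en-15-oic acid (CNP0138726.1) | CC(=O)O[C@H]1CC[C@]2(C)[C@H](CC=C(C)[C@H]2CC[C@@H](C)CC(=O)O)[C@]1(C)CO | target

## Step count and risks

Total steps: 8. Longest linear sequence: 7 (1 → 2 → 4 → 5 → 6 → 9 → 15 → 16; step 6 is a one-step side branch).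

Stereocentres: C4, C5, C9 and C10 come unchanged from 1; C3 is set in step 5; C13 is set in step 8.

Three steps most likely to fail:

**Step 4 (secondary-selective oxidation).** The molybdate system may be slow on the neopentyl C3 carbinol, may also touch the C19 hydroxyl, or the carbonate may trigger retro-aldol loss of formaldehyde from 6. The fallback sets out from 5 and comes back at 6. The primary hydroxyl is silylated selectively (Et3SiCl, imidazole, CH2Cl2, −40 °C) to give the 19-O-triethylsilyl ether F1. Dess–Martin periodinane (NaHCO3, CH2Cl2) then oxidises the only free hydroxyl to the 19-O-triethylsilyl 3-ketone F2. HF·pyridine (THF, 0 °C) removes the silyl group under non-basic conditions to give 6.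

**Step 5 (the proposed new Tishchenko relay).** Formaldehyde may oligomerise or hydroxymethylate C2, turnover on samarium may be poor, or acetylation of the hindered axial alcohol may be sluggish. The fallback uses known chemistry, sets out from 6 and comes back at 9. A classical Evans–Tishchenko reduction with acetaldehyde (SmI2 30 mol%, CH3CHO 10 equiv, THF, −10 °C) gives the axial 3-alcohol 19-acetate F3 by the same intramolecular hydride delivery. Ac2O/DMAP/pyridine gives the 3,19-diacetate F4. The primary acetate is then cleaved in preference to the hindered axial secondary one (K2CO3, MeOH, 0 °C, monitored) to give 9.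

**Step 8 (hydrogenation that sets C13).** The sense and level of induction are unproven for a 3-methyl-3-enoic acid used as an E/Z mixture; the (S)-ligand is a first choice and the (R)-ligand would give the 13S epimer. Ruthenium hydride may also move the alkene into conjugation, and the C13 epimers would be hard to separate at the last step. The fallback sets out from aldehyde 14 and comes back at 16.
- Wittig reaction with (1-methoxyethylidene)triphenylphosphorane gives the C12 enol ether F5.
- Aqueous acid (PPTS, acetone–H2O) gives the methyl ketone F6.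
- Horner–Wadsworth–Emmons reaction with allyl diethylphosphonoacetate (NaH, THF) gives the (E)-allyl enoate F7, the minor Z isomer being removed by chromatography.
- Copper hydride asymmetric conjugate reduction of this geometrically pure β,β-disubstituted enoate (Cu(OAc)2·H2O, (S)-DTBM-SEGPHOS or its antipode as required, polymethylhydrosiloxane, t-BuOH, toluene; fluoride work-up) gives the saturated allyl ester F8 with C13 R.
- Pd(PPh3)4 and morpholine (THF) remove the allyl group without touching the acetate to give 16.

Further compounds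
F1 | step 4 | (3R)-12,12-dimethoxy-19-(triethylsilyloxy)-13,14,15,16-tetranor-ent-labd-7-en-3-ol | O[C@@H]1CC[C@]2(C)[C@H](CC=C(C)[C@H]2CC(OC)OC)[C@]1(C)CO[Si](CC)(CC)CC
F2 | step 4 | 12,12-dimethoxy-19-(triethylsilyloxy)-13,14,15,16-tetranor-ent-labd-7-en-3-one | O=C1CC[C@]2(C)[C@H](CC=C(C)[C@H]2CC(OC)OC)[C@]1(C)CO[Si](CC)(CC)CC
F3 | step 5 | (3S)-3-hydroxy (axial)-12,12-dimethoxy-13,14,15,16-tetranor-ent-labd-7-en-19-yl acetate | O[C@H]1CC[C@]2(C)[C@H](CC=C(C)[C@H]2CC(OC)OC)[C@]1(C)COC(C)=O
F4 | step 5 | (3S)-3,19-diacetoxy-12,12-dimethoxy-13,14,15,16-tetranor-ent-labd-7-ene | CC(=O)O[C@H]1CC[C@]2(C)[C@H](CC=C(C)[C@H]2CC(OC)OC)[C@]1(C)COC(C)=O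
F5 | step 8 | (3S)-3-acetoxy-13-methoxy-14,15-dinor-ent-labda-7,12-dien-19-ol (enol ether, E/Z) | CC(=O)O[C@H]1CC[C@]2(C)[C@H](CC=C(C)[C@H]2CC=C(C)OC)[C@]1(C)CO
F6 | step 8 | (3S)-3-acetoxy-19-hydroxy-14,15-dinor-ent-labd-7-en-13-one | CC(=O)O[C@H]1CC[C@]2(C)[C@H](CC=C(C)[C@H]2CCC(C)=O)[C@]1(C)CO
F7 | step 8 | allyl (3S,13E)-3-acetoxy-19-hydroxy-ent-labda-7,13-dien-15-oate | CC(=O)O[C@H]1CC[C@]2(C)[C@H](CC=C(C)[C@H]2CC/C(C)=C/C(=O)OCC=C)[C@]1(C)CO
F8 | step 8 | allyl (3S,13R)-3-acetoxy-19-hydroxy-ent-labd-7-en-15-oate | CC(=O)O[C@H]1CC[C@]2(C)[C@H](CC=C(C)[C@H]2CC[C@@H](C)CC(=O)OCC=C)[C@]1(C)CO
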